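Verticillane numbering is used. The cyclohexene ring is cut at its CH2–CH2 unit (C13–C14): C12–C13 and C14–C1. Its ends, butenolide α-carbon C12 and ring-fusion carbon C1, are 1,4-related and carry C18 (lactone carbonyl) and C2 (first macrocycle CH2); these two carbons are tied together as a temporary etheno bridge, which makes 3-ethoxy-6,6-dimethylcyclohexa-2,4-dienone the precursor. One catalytic asymmetric Diels–Alder reaction with acrolein, an ethylene equivalent, forms both bonds and sets C1. Decarbonylation and ozonolysis of the enol ether bridge then release the ring as β-keto ester (C18) and aldehyde (C2). B-alkyl Suzuki coupling and a Nozaki–Hiyama–Kishi macrocyclisation, closing macrocycle and butenolide together, finish the route.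

Key step: step 3

Numbering: C1 ring-fusion CH; C2, C3 CH2; C4 (=C20H2); C5 CH2; C6 CH–OAc; C7=C8(CH3); C9 CH2; C10 lactone CH–O; C11=C12 butenolide alkene; C13, C14 ring CH2; C15 CMe2; C18 lactone C=O.

Assumption: the sense of induction in catalyst-controlled step 10 is taken from the accepted transition-state model of the parent reaction; should the product prove antipodal, the enantiomeric catalyst is used and nothing else changes. The enantiomer of the catalyst in step 3 is chosen so that, with the expected regiochemistry, the (1R,2R,4R) adduct is formed.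

Step 1
Reactants: 1 3-ethoxycyclohex-2-en-1-one
Product: 3 3-ethoxy-6,6-dimethylcyclohex-2-en-1-one, via monomethyl enone 2 (not isolated)
Conditions: LiN(iPr)2, THF, −78 °C; MeI; then LiN(iPr)2, −78 °C; MeI, to 0 °C
Reagents that add atoms: iodomethane, CI
Why: Stork–Danheiser alkylation: kinetic deprotonation of the vinylogous ester occurs at the α′ carbon and two successive methylations should install the gem-dimethyl group (the future C15), with no stereocentre formed.

Step 2
Reactants: 3 3-ethoxy-6,6-dimethylcyclohex-2-en-1-one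
Product: 5 3-ethoxy-6,6-dimethylcyclohexa-2,4-dien-1-one, via silyl dienol ether 4 (not isolated)
Conditions: LiN(iPr)2, Me3SiCl, THF, −78 °C; then Pd(OAc)2, MeCN, 25 °C
Reagents that add atoms: none
Why: Saegusa–Ito oxidation: with the α′ carbon quaternary the only acidic position is C4 of the enone, the derived 1-silyloxy-1,3-diene is palladated by Pd(OAc)2 and loses the neighbouring hydrogen by β-hydride elimination to give the 2,4-dienone, which cannot tautomerise to a phenol and has no stereocentre.

Step 3
Reactants: 5 3-ethoxy-6,6-dimethylcyclohexa-2,4-dien-1-one; 6 acrolein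
Product: 7 (1R,2R,4R)-5-ethoxy-7,7-dimethyl-8-oxobicyclo[2.2.2]oct-5-ene-2-carbaldehyde (CHO endo, syn to the enol ether bridge)
Conditions: B-o-tolyl oxazaborolidine from α,α-diphenylprolinol (20 mol %, in the antipode that leads to 7), Tf2NH (18 mol %), acrolein (3 equiv), CH2Cl2, −78 to −40 °C; Et3N quench
Reagents that add atoms: none
Why: Normal-electron-demand Diels–Alder cycloaddition between the s-cis-locked diene C12=C18(OEt)–C2=C1 of 5 and acrolein activated as its complex with the chiral oxazaborolidinium ion; the closest known reaction type is the oxazaborolidinium-catalysed endo addition of enals to cyclohexa-1,3-dienes. The future cyclohexene ring (C1–C14–C13–C12–C11–C15) closes by a concerted but asynchronous suprafacial [4+2] addition in which C12–C13 (acrolein β-carbon to the ethoxy-activated diene terminus) leads and C14–C1 follows, so that a bicyclo[2.2.2]octenone results. C1 is set by the choice of diene face, which is dictated jointly by the catalyst-shielded face of the enal, the endo orientation of CHO and the regiochemistry; bridgehead C12 is coupled to C1, C14 carries the endo CHO, and both of these centres are erased in steps 4 to 7. The step therefore needs high regio-, endo- and enantioface selectivity, because after excision of CHO any regio- or exo-isomer becomes the enantiomer of 8. The ethoxy group secures the regiochemistry by making C12 the nucleophilic terminus, the Lewis acid secures endo addition, and the quaternary C15 prevents tautomerisation of the dienone. The bridgehead positions protect C1 and C12 from epimerisation until the temporary C18=C2 bridge is cleaved.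

Step 4
Reactants: 7 (1R,2R,4R)-5-ethoxy-7,7-dimethyl-8-oxobicyclo[2.2.2]oct-5-ene-2-carbaldehyde
Product: 8 (1R,4S)-6-ethoxy-3,3-dimethylbicyclo[2.2.2]oct-5-en-2-one
Conditions: RhCl(PPh3)3 (1.1 equiv), toluene, 110 °C
Reagents that add atoms: none
Why: Tsuji–Wilkinson decarbonylation: monovalent rhodium inserts into the formyl C–H bond, extrudes CO and reductively eliminates C–H, so that C14 becomes a CH2 group while the non-enolisable ketone, the enol ether and both bridgehead stereocentres are untouched.

Step 5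
Reactants: 8 (1R,4S)-6-ethoxy-3,3-dimethylbicyclo[2.2.2]oct-5-en-2-one
Product: 10 ethyl (4R)-4-formyl-3,3-dimethyl-2-oxocyclohexane-1-carboxylate, via ethoxy ozonide 9 (not isolated)
Conditions: O3, CH2Cl2, −78 °C; then PPh3, −78 to 25 °C
Reagents that add atoms: ozone, [O-][O+]=O
Why: Ozonolysis of the electron-rich enol ether bridge cleaves C18=C2 only, the ethoxy-bearing carbon emerging as the ethyl ester on C12 and C2 as the aldehyde on C1, and the neutral reductive work-up should leave the C1 stereocentre (now α to the aldehyde) unchanged, while C12 becomes an epimerisable β-keto ester centre of no consequence.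

Step 6
Reactants: 10 ethyl (4R)-4-formyl-3,3-dimethyl-2-oxocyclohexane-1-carboxylate
Product: 11 ethyl (4S)-4-ethenyl-3,3-dimethyl-2-oxocyclohexane-1-carboxylate
Conditions: Zn, CH2I2, Ti(OiPr)4, THF, 25 °C
Reagents that add atoms: diiodomethane, ICI
Why: Takai-type methylenation with the CH2I2/Zn/Ti(OiPr)4 reagent is non-basic and selective for aldehydes, so the ketone and ester are spared and C1 is not epimerised (the descriptor changes from R to S only because of the priority rules).

Step 7
Reactants: 11 ethyl (4S)-4-ethenyl-3,3-dimethyl-2-oxocyclohexane-1-carboxylate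
Product: 12 ethyl (4S)-4-ethenyl-3,3-dimethyl-2-{[(trifluoromethyl)sulfonyl]oxy}cyclohex-1-ene-1-carboxylate
Conditions: NaH, Et2O, 0 °C; then Tf2O, −78 to 0 °C
Reagents that add atoms: trifluoromethanesulfonic anhydride, O=S(=O)(OS(=O)(=O)C(F)(F)F)C(F)(F)F
Why: O-Sulfonylation of the sodium enolate of the β-keto ester: enolisation is possible only towards C12 because C15 is quaternary, so the C11=C12 enol triflate should form as a single regioisomer with C1 untouched.

Step 8
Reactants: 13 tert-butyl(but-3-yn-1-yloxy)dimethylsilane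
Product: 16 (2E)-5-{[tert-butyl(dimethyl)silyl]oxy}-3-methylpent-2-en-1-ol, via alkenylalane 14 (not isolated), via lithium alanate 15 (not isolated)
Conditions: AlMe3, Cp2ZrCl2 (20 mol %), CH2Cl2, 0 to 25 °C; n-BuLi, THF, −78 °C; (CH2O)n, to 25 °C
Reagents that add atoms: trimethylaluminium, C[Al](C)C; paraformaldehyde (reacting as formaldehyde), C=O
Why: Zirconium-catalysed carboalumination (Negishi) adds methyl and aluminium syn across the terminal alkyne with methyl on the internal carbon, which fixes the E geometry of the future C7=C8 alkene, and the derived alanate is hydroxymethylated by formaldehyde with retention.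

Step 9
Reactants: 16 (2E)-5-{[tert-butyl(dimethyl)silyl]oxy}-3-methylpent-2-en-1-ol
Product: 17 (2E)-5-{[tert-butyl(dimethyl)silyl]oxy}-3-methylpent-2-enal
Conditions: MnO2, CH2Cl2, 25 °C
Reagents that add atoms: none
Why: Selective oxidation of the allylic alcohol with MnO2 should give the enal (C6 aldehyde) without touching the silyl ether or the alkene geometry.

Step 10
Reactants: 17 (2E)-5-{[tert-butyl(dimethyl)silyl]oxy}-3-methylpent-2-enal; 18 allenylboronic acid pinacol ester
Product: 20 (4S,5E)-8-{[tert-butyl(dimethyl)silyl]oxy}-6-methyloct-5-en-1-yn-4-ol, via pinacol borate 19 (not isolated)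
Conditions: (S)-3,3′-bis(2,4,6-triisopropylphenyl)-1,1′-binaphthyl-2,2′-diyl hydrogen phosphate (5 mol %), 4 Å molecular sieves, toluene, −20 °C; aqueous NaHCO3 work-up
Reagents that add atoms: none
Why: Chiral phosphoric acid-catalysed propargylboration: the allenylboronate adds to the aldehyde through a closed six-membered SE2′ transition state organised by the phosphate, which selects one carbonyl face and should set C6 as S, and the borate is hydrolysed on work-up.

Step 11
Reactants: 20 (4S,5E)-8-{[tert-butyl(dimethyl)silyl]oxy}-6-methyloct-5-en-1-yn-4-ol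
Product: 21 (4S,5E)-8-{[tert-butyl(dimethyl)silyl]oxy}-6-methyloct-5-en-1-yn-4-yl acetate
Conditions: Ac2O, pyridine, DMAP (cat.), CH2Cl2, 0 to 25 °C
Reagents that add atoms: acetic anhydride, CC(=O)OC(C)=O
Why: Acylation of the secondary alcohol under DMAP catalysis installs the C6 acetate of the target without affecting the stereocentre.

Step 12
Reactants: 21 (4S,5E)-8-{[tert-butyl(dimethyl)silyl]oxy}-6-methyloct-5-en-1-yn-4-yl acetate
Product: 23 (4S,5E)-8-{[tert-butyl(dimethyl)silyl]oxy}-2-iodo-6-methylocta-1,5-dien-4-yl acetate, via iodoalkenylborane 22 (not isolated)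
Conditions: B-iodo-9-BBN, pentane, −20 °C; then AcOH, 0 °C
Reagents that add atoms: B-iodo-9-borabicyclo[3.3.1]nonane, IB1C2CCCC1CCC2
Why: Syn iodoboration of the terminal alkyne places iodine on the internal carbon and protodeboronation with acetic acid then gives the 2-iodo-1-alkene (C4), while the trisubstituted alkene does not react and C6 is untouched.

Step 13
Reactants: 23 (4S,5E)-8-{[tert-butyl(dimethyl)silyl]oxy}-2-iodo-6-methylocta-1,5-dien-4-yl acetate
Product: 24 (4S,5E)-8-hydroxy-2-iodo-6-methylocta-1,5-dien-4-yl acetate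
Conditions: HF·pyridine, pyridine, THF, 0 to 25 °C
Reagents that add atoms: none
Why: Fluoride-mediated cleavage of the primary silyl ether under conditions that should leave the acetate and the alkenyl iodide intact.

Step 14
Reactants: 12 ethyl (4S)-4-ethenyl-3,3-dimethyl-2-{[(trifluoromethyl)sulfonyl]oxy}cyclohex-1-ene-1-carboxylate; 24 (4S,5E)-8-hydroxy-2-iodo-6-methylocta-1,5-dien-4-yl acetate
Product: 26 ethyl (4R)-4-[(5S,6E)-5-(acetyloxy)-9-hydroxy-7-methyl-3-methylidenenon-6-en-1-yl]-3,3-dimethyl-2-{[(trifluoromethyl)sulfonyl]oxy}cyclohex-1-ene-1-carboxylate, via alkylborane 25 (not isolated)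
Conditions: 12, 9-BBN, THF, 0 to 25 °C; then 24, Pd(dppf)Cl2 (10 mol %), AsPh3, Cs2CO3, DMF/H2O, 25 °C
Reagents that add atoms: none
Why: Anti-Markovnikov hydroboration of the vinyl group (the tetrasubstituted enol triflate is inert to 9-BBN) followed by B-alkyl Suzuki–Miyaura coupling, in which zerovalent palladium should insert into the unhindered alkenyl iodide at room temperature much faster than into the tetrasubstituted enol triflate flanked by C15, forms C3–C4 and the exocyclic methylene without touching a stereocentre.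

Step 15
Reactants: 26 ethyl (4R)-4-[(5S,6E)-5-(acetyloxy)-9-hydroxy-7-methyl-3-methylidenenon-6-en-1-yl]-3,3-dimethyl-2-{[(trifluoromethyl)sulfonyl]oxy}cyclohex-1-ene-1-carboxylate
Product: 27 ethyl (4R)-4-[(5S,6E)-5-(acetyloxy)-7-methyl-3-methylidene-9-oxonon-6-en-1-yl]-3,3-dimethyl-2-{[(trifluoromethyl)sulfonyl]oxy}cyclohex-1-ene-1-carboxylate
Conditions: Dess–Martin periodinane, NaHCO3, CH2Cl2, 0 °C; used crude
Reagents that add atoms: none
Why: Dess–Martin oxidation under bicarbonate buffering should give the β,γ-unsaturated C10 aldehyde without migration of the C7=C8 double bond.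

Step 16
Reactants: 27 ethyl (4R)-4-[(5S,6E)-5-(acetyloxy)-7-methyl-3-methylidene-9-oxonon-6-en-1-yl]-3,3-dimethyl-2-{[(trifluoromethyl)sulfonyl]oxy}cyclohex-1-ene-1-carboxylate
Product: 29 (1R,6S,7E,10R)-6-acetoxyverticilla-4(20),7,11-trien-18,10-olide (CNP0289913.1), via macrocyclic hydroxy ester 28 (not isolated)
Conditions: CrCl2 (8 equiv), NiCl2 (2 mol %), DMSO/THF, 25 °C, 2 mM; aqueous NH4Cl; PPTS (cat.), CH2Cl2, 25 °C
Reagents that add atoms: none
Why: Nozaki–Hiyama–Kishi reaction: zerovalent nickel inserts into the enol triflate, transmetalation gives the alkenylchromium species, and its intramolecular 1,2-addition to the aldehyde forms C10–C11 and the twelve-membered ring, after which the γ-hydroxy enoate lactonises to the butenolide; C10 should be set as R by substrate control, because the tether from C1 can only deliver C9 on the face of the ring that carries C2 while chromium chelated by the ester places the oxygen on the C12 side.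

Compound list
1 | 3-ethoxycyclohex-2-en-1-one | CCOC1=CC(=O)CCC1 | starting material
2 | 3-ethoxy-6-methylcyclohex-2-en-1-one (racemic, not isolated) | CCOC1=CC(=O)C(C)CC1 | intermediate
3 | 3-ethoxy-6,6-dimethylcyclohex-2-en-1-one | CCOC1=CC(=O)C(C)(C)CC1 | intermediate
4 | [(3-ethoxy-6,6-dimethylcyclohexa-1,3-dien-1-yl)oxy]trimethylsilane (not isolated) | CCOC1=CCC(C)(C)C(O[Si](C)(C)C)=C1 | intermediate
5 | 3-ethoxy-6,6-dimethylcyclohexa-2,4-dien-1-one | CCOC1=CC(=O)C(C)(C)C=C1 | intermediate
6 | acrolein (prop-2-enal) | C=CC=O | starting material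
7 | (1R,2R,4R)-5-ethoxy-7,7-dimethyl-8-oxobicyclo[2.2.2]oct-5-ene-2-carbaldehyde | CCOC1=C[C@@H]2[C@H](C=O)C[C@H]1C(=O)C2(C)C | intermediate
8 | (1R,4S)-6-ethoxy-3,3-dimethylbicyclo[2.2.2]oct-5-en-2-one | CCOC1=C[C@@H]2CC[C@H]1C(=O)C2(C)C | intermediate
9 | ethoxy ozonide of 8 (1,2,4-trioxolane across the former enol ether carbons; ozonide carbons unassigned; not isolated) | CCOC12OOC(O1)[C@@H]3CC[C@H]2C(=O)C3(C)C | intermediate
10 | ethyl (4R)-4-formyl-3,3-dimethyl-2-oxocyclohexane-1-carboxylate (C1 epimers and enol) | CCOC(=O)C1CC[C@@H](C=O)C(C)(C)C1=O | intermediate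
11 | ethyl (4S)-4-ethenyl-3,3-dimethyl-2-oxocyclohexane-1-carboxylate (C1 epimers and enol) | CCOC(=O)C1CC[C@@H](C=C)C(C)(C)C1=O | intermediate
12 | ethyl (4S)-4-ethenyl-3,3-dimethyl-2-{[(trifluoromethyl)sulfonyl]oxy}cyclohex-1-ene-1-carboxylate | CCOC(=O)C1=C(OS(=O)(=O)C(F)(F)F)C(C)(C)[C@H](C=C)CC1 | intermediate
13 | tert-butyl(but-3-yn-1-yloxy)dimethylsilane | C#CCCO[Si](C)(C)C(C)(C)C | starting material
14 | {(1E)-4-{[tert-butyl(dimethyl)silyl]oxy}-2-methylbut-1-en-1-yl}dimethylalane (not isolated) | C[Al](C)/C=C(\C)CCO[Si](C)(C)C(C)(C)C | intermediate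
15 | lithium butyl{(1E)-4-{[tert-butyl(dimethyl)silyl]oxy}-2-methylbut-1-en-1-yl}dimethylalanate (not isolated) | [Li+].CCCC[Al-](C)(C)/C=C(\C)CCO[Si](C)(C)C(C)(C)C | intermediate
16 | (2E)-5-{[tert-butyl(dimethyl)silyl]oxy}-3-methylpent-2-en-1-ol | OC/C=C(\C)CCO[Si](C)(C)C(C)(C)C | intermediate
17 | (2E)-5-{[tert-butyl(dimethyl)silyl]oxy}-3-methylpent-2-enal | O=C/C=C(\C)CCO[Si](C)(C)C(C)(C)C | intermediate
18 | allenylboronic acid pinacol ester (4,4,5,5-tetramethyl-2-(propa-1,2-dien-1-yl)-1,3,2-dioxaborolane) | C=C=CB1OC(C)(C)C(C)(C)O1 | starting material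
19 | pinacol borate of 20 (O-boryl ether, not isolated) | C#CC[C@H](OB1OC(C)(C)C(C)(C)O1)/C=C(\C)CCO[Si](C)(C)C(C)(C)C | intermediate
20 | (4S,5E)-8-{[tert-butyl(dimethyl)silyl]oxy}-6-methyloct-5-en-1-yn-4-ol | C#CC[C@H](O)/C=C(\C)CCO[Si](C)(C)C(C)(C)C | intermediate
21 | (4S,5E)-8-{[tert-butyl(dimethyl)silyl]oxy}-6-methyloct-5-en-1-yn-4-yl acetate | C#CC[C@H](OC(C)=O)/C=C(\C)CCO[Si](C)(C)C(C)(C)C | intermediate
22 | (1Z,4S,5E)-1-(9-borabicyclo[3.3.1]nonan-9-yl)-8-{[tert-butyl(dimethyl)silyl]oxy}-2-iodo-6-methylocta-1,5-dien-4-yl acetate (not isolated) | I/C(C[C@H](OC(C)=O)/C=C(\C)CCO[Si](C)(C)C(C)(C)C)=C\B1C2CCCC1CCC2 | intermediate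
23 | (4S,5E)-8-{[tert-butyl(dimethyl)silyl]oxy}-2-iodo-6-methylocta-1,5-dien-4-yl acetate | C=C(I)C[C@H](OC(C)=O)/C=C(\C)CCO[Si](C)(C)C(C)(C)C | intermediate
24 | (4S,5E)-8-hydroxy-2-iodo-6-methylocta-1,5-dien-4-yl acetate | C=C(I)C[C@H](OC(C)=O)/C=C(\C)CCO | intermediate
25 | ethyl (4R)-4-[2-(9-borabicyclo[3.3.1]nonan-9-yl)ethyl]-3,3-dimethyl-2-{[(trifluoromethyl)sulfonyl]oxy}cyclohex-1-ene-1-carboxylate (not isolated) | CCOC(=O)C1=C(OS(=O)(=O)C(F)(F)F)C(C)(C)[C@H](CCB2C3CCCC2CCC3)CC1 | intermediate
26 | ethyl (4R)-4-[(5S,6E)-5-(acetyloxy)-9-hydroxy-7-methyl-3-methylidenenon-6-en-1-yl]-3,3-dimethyl-2-{[(trifluoromethyl)sulfonyl]oxy}cyclohex-1-ene-1-carboxylate | CCOC(=O)C1=C(OS(=O)(=O)C(F)(F)F)C(C)(C)[C@H](CCC(=C)C[C@H](OC(C)=O)/C=C(\C)CCO)CC1 | intermediate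
27 | ethyl (4R)-4-[(5S,6E)-5-(acetyloxy)-7-methyl-3-methylidene-9-oxonon-6-en-1-yl]-3,3-dimethyl-2-{[(trifluoromethyl)sulfonyl]oxy}cyclohex-1-ene-1-carboxylate | CCOC(=O)C1=C(OS(=O)(=O)C(F)(F)F)C(C)(C)[C@H](CCC(=C)C[C@H](OC(C)=O)/C=C(\C)CC=O)CC1 | intermediate
28 | ethyl (1R,6S,7E,10R)-6-acetoxy-10-hydroxyverticilla-4(20),7,11-trien-18-oate (macrocyclic hydroxy ester, not isolated) | C=C1CC[C@@H]2CCC(C(=O)OCC)=C([C@@H](C/C(C)=C/[C@@H](OC(C)=O)C1)O)C2(C)C | intermediate
29 | (1R,6S,7E,10R)-6-acetoxyverticilla-4(20),7,11-trien-18,10-olide (CNP0289913.1) | C=C1CC[C@@H]2CCC3=C([C@@H](C/C(C)=C/[C@@H](OC(C)=O)C1)OC3=O)C2(C)C | target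

Total step count: 16. Longest linear sequence: 10 steps (steps 1 to 7, then 14 to 16); the side-chain fragment 24 takes 6 steps (8 to 13).

Steps most likely to fail, each with a fallback

1. Step 3. The basic vinylogous-ester carbonyl of 5 may compete with acrolein for the boron Lewis acid, so that an uncatalysed background cycloaddition erodes facial, endo and regiochemical control, all three of which feed into the enantiomeric purity of 8. In that case the chirality is delivered through a two-point-binding dienophile and the traceless group is a carboxyl instead of a formyl group. Setting out from 5, cycloaddition with 3-acryloyl-1,3-oxazolidin-2-one under catalysis by the divalent copper complex [Cu(t-Bu-box)](SbF6)2 (ligand antipode chosen as in the assumption; CH2Cl2, −40 °C) should give the endo imide adduct F1. LiOH/H2O2 (THF/H2O, 0 °C) then removes the oxazolidinone to give the carboxylic acid F2. Esterification with N-hydroxypyridine-2-thione (EDC, DMAP) gives the thiohydroxamate ester F3, and photolysis with t-BuSH (Barton decarboxylation) replaces the carboxyl group by hydrogen and comes back to the route at 8.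

2. Step 16. During ring closure the alkenylchromium may add to the other face of the aldehyde (poor facial selectivity), which gives the C10 epimer that cannot lactonise without forcing C9 onto the wrong face of the ring. Facial control is then handed to a reagent. Setting out from 27, the ring closure would in that event deliver the (10S)-hydroxy ester F4; Dess–Martin oxidation converts it into the macrocyclic γ-keto enoate F5. Corey–Bakshi–Shibata reduction with the (S)-methyl oxazaborolidine and catecholborane (tetrasubstituted alkenyl group as the large substituent, −78 °C, so that the alkenes are not hydroborated) should then give 28, where the route is rejoined and lactonisation leads to 29.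

3. Step 14. Zerovalent palladium may insert competitively into the enol triflate, so that the borane oligomerises instead of cross-coupling. The triflate is then introduced only after the coupling. Setting out from 11, silylation (TBSOTf, Et3N, CH2Cl2) gives the silyl enol ether F6; hydroboration with 9-BBN gives the alkylborane F7, which is coupled under the same palladium conditions with the silyl-protected iodide 23 to give the bis-silyl coupling product F8. CsF and PhNTf2 (DME) convert the enol silyl ether directly into the enol triflate F9, and HF·pyridine then removes the primary silyl ether, which comes back to the route at 26.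

Further compounds
F1 | step 3 | 3-{[(1R,2R,4R)-5-ethoxy-7,7-dimethyl-8-oxobicyclo[2.2.2]oct-5-en-2-yl]carbonyl}-1,3-oxazolidin-2-one | CCOC1=C[C@@H]2[C@H](C(=O)N3CCOC3=O)C[C@H]1C(=O)C2(C)C
F2 | step 3 | (1R,2R,4R)-5-ethoxy-7,7-dimethyl-8-oxobicyclo[2.2.2]oct-5-ene-2-carboxylic acid | CCOC1=C[C@@H]2[C@H](C(=O)O)C[C@H]1C(=O)C2(C)C
F3 | step 3 | 2-thioxopyridin-1(2H)-yl (1R,2R,4R)-5-ethoxy-7,7-dimethyl-8-oxobicyclo[2.2.2]oct-5-ene-2-carboxylate | CCOC1=C[C@@H]2[C@H](C(=O)On3ccccc3=S)C[C@H]1C(=O)C2(C)C
F4 | step 16 | ethyl (1R,6S,7E,10S)-6-acetoxy-10-hydroxyverticilla-4(20),7,11-trien-18-oate | C=C1CC[C@@H]2CCC(C(=O)OCC)=C([C@H](C/C(C)=C/[C@@H](OC(C)=O)C1)O)C2(C)C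
F5 | step 16 | ethyl (1R,6S,7E)-6-acetoxy-10-oxoverticilla-4(20),7,11-trien-18-oate | C=C1CC[C@@H]2CCC(C(=O)OCC)=C(C(=O)C/C(C)=C/[C@@H](OC(C)=O)C1)C2(C)C
F6 | step 14 | ethyl (4S)-2-{[tert-butyl(dimethyl)silyl]oxy}-4-ethenyl-3,3-dimethylcyclohex-1-ene-1-carboxylate | CCOC(=O)C1=C(O[Si](C)(C)C(C)(C)C)C(C)(C)[C@H](C=C)CC1
F7 | step 14 | ethyl (4R)-4-[2-(9-borabicyclo[3.3.1]nonan-9-yl)ethyl]-2-{[tert-butyl(dimethyl)silyl]oxy}-3,3-dimethylcyclohex-1-ene-1-carboxylate | CCOC(=O)C1=C(O[Si](C)(C)C(C)(C)C)C(C)(C)[C@H](CCB2C3CCCC2CCC3)CC1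
F8 | step 14 | ethyl (4R)-4-[(5S,6E)-5-(acetyloxy)-9-{[tert-butyl(dimethyl)silyl]oxy}-7-methyl-3-methylidenenon-6-en-1-yl]-2-{[tert-butyl(dimethyl)silyl]oxy}-3,3-dimethylcyclohex-1-ene-1-carboxylate | CCOC(=O)C1=C(O[Si](C)(C)C(C)(C)C)C(C)(C)[C@H](CCC(=C)C[C@H](OC(C)=O)/C=C(\C)CCO[Si](C)(C)C(C)(C)C)CC1
F9 | step 14 | ethyl (4R)-4-[(5S,6E)-5-(acetyloxy)-9-{[tert-butyl(dimethyl)silyl]oxy}-7-methyl-3-methylidenenon-6-en-1-yl]-3,3-dimethyl-2-{[(trifluoromethyl)sulfonyl]oxy}cyclohex-1-ene-1-carboxylate | CCOC(=O)C1=C(OS(=O)(=O)C(F)(F)F)C(C)(C)[C@H](CCC(=C)C[C@H](OC(C)=O)/C=C(\C)CCO[Si](C)(C)C(C)(C)C)CC1
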